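**Strategy.** Numbering the 14-membered ring from the ester-bearing carbon (C1) through its olefinic partner C2 and the stereocentre C4 round to C14, the ring holds the 1,5-diene C11=C12–C13–C14–C1=C2. Its central bond C13–C14 joins two allylic methylenes that are both natural electrophiles. C13 is reversed in polarity as a sulfone-stabilised allyl carbanion and attacks the methylene C14 of a Morita–Baylis–Hillman acetate, CH2=C(CO2Me)–CH(OAc)–. Addition–elimination closes the ring, shifts the double bond into C1=C2 and converges both acetate epimers on the E-enoate. The acyclic precursor comes from farnesyl bromide; C4 is set by a Johnson–Claisen rearrangement, and the sulfonyl group is finally removed by palladium-catalysed hydride reduction.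

Key step: step 9

Remark: the target SMILES is read as the (4R) enantiomer with all four stereodefined double bonds E; side-chain carbons are C15 (on C4) to C19, and the allylborane of step 3 is taken as the commercial reagent solution.

**Step 1**
Reactants: 1 (2E,6E)-farnesyl bromide; 2 sodium benzenesulfinate
Product: 3 (2E,6E)-farnesyl phenyl sulfone
Conditions: DMF, rt
Reagents that add atoms: none
Why: SN2 displacement of the primary allylic bromide by the soft sulfur atom of the sulfinate (S-alkylation) should give the allylic sulfone with both E double bonds untouched, installing at the outset the group that later reverses the polarity of C13.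

**Step 2**
Reactants: 3 (2E,6E)-farnesyl phenyl sulfone
Product: 5 (2E,6E,10E)-2,6,10-trimethyl-12-(phenylsulfonyl)dodeca-2,6,10-trienal, via hydroxy sulfone 4 (not isolated)
Conditions: SeO2 (cat.), tBuOOH, salicylic acid (cat.), CH2Cl2, rt; then MnO2, CH2Cl2, rt
Reagents that add atoms: tert-butyl hydroperoxide, CC(C)(C)OO (oxygen relayed by selenium dioxide, O=[Se]=O)
Why: Riley allylic oxidation (ene reaction of SeO2, then a [2,3]-sigmatropic shift) is expected to attack the E-methyl group of the terminal, most electron-rich trisubstituted olefin, the olefin next to the sulfonyl group being deactivated, and MnO2 then converges the allylic alcohol 4 and any over-oxidised material on the E-enal.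

**Step 3**
Reactants: 5 (2E,6E,10E)-2,6,10-trimethyl-12-(phenylsulfonyl)dodeca-2,6,10-trienal; 6 (+)-B-allyldiisopinocampheylborane
Product: 8 (4R,5E,9E,13E)-5,9,13-trimethyl-15-(phenylsulfonyl)pentadeca-1,5,9,13-tetraen-4-ol, via borinate ester 7 (not isolated)
Conditions: Et2O, −78 °C; then NaOH, H2O2, 0 °C to rt
Reagents that add atoms: none
Why: Brown allylboration through a closed chair-like six-membered transition state, in which the isopinocampheyl groups derived from (−)-α-pinene should deliver the allyl group to the Re face of the aldehyde and so set the R carbinol centre (the future C16), with 1,2-addition only.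

**Step 4**
Reactants: 8 (4R,5E,9E,13E)-5,9,13-trimethyl-15-(phenylsulfonyl)pentadeca-1,5,9,13-tetraen-4-ol; 9 2-methyl-2-butene
Product: 10 (5R,6E,10E,14E)-2,6,10,14-tetramethyl-16-(phenylsulfonyl)hexadeca-2,6,10,14-tetraen-5-ol
Conditions: second-generation Grubbs catalyst RuCl2(=CHPh)(PCy3)(H2IMes) (cat.), 2-methyl-2-butene/CH2Cl2, 40 °C
Reagents that add atoms: none
Why: Olefin cross-metathesis in which only the monosubstituted terminal olefin should enter the catalytic cycle at a useful rate, the trisubstituted olefins of the chain being spectators, so that the excess 2-methyl-2-butene caps it as the isopropylidene (prenyl) terminus without touching the carbinol centre.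

**Step 5**
Reactants: 10 (5R,6E,10E,14E)-2,6,10,14-tetramethyl-16-(phenylsulfonyl)hexadeca-2,6,10,14-tetraen-5-ol; 11 triethyl orthoacetate
Product: 13 ethyl (3R,4E)-3-[(3E,7E)-3,7-dimethyl-9-(phenylsulfonyl)nona-3,7-dien-1-yl]-4,8-dimethylnona-4,7-dienoate, via ketene acetal 12 (not isolated)
Conditions: EtCO2H (cat.), 135 °C, EtOH distilled off
Reagents that add atoms: none
Why: Johnson–Claisen rearrangement, in which ketene acetal 12 should react through a chair transition state with the prenyl-bearing carbinol substituent equatorial, giving the E C15=C16 double bond and, by suprafacial 1,3-transfer of chirality from the C16–O bond to the new C3–C4 bond, the R configuration at C4.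

**Step 6**
Reactants: 13 ethyl (3R,4E)-3-[(3E,7E)-3,7-dimethyl-9-(phenylsulfonyl)nona-3,7-dien-1-yl]-4,8-dimethylnona-4,7-dienoate
Product: 15 (3R,4E)-3-[(3E,7E)-3,7-dimethyl-9-(phenylsulfonyl)nona-3,7-dien-1-yl]-4,8-dimethylnona-4,7-dienal, via aluminium hemiacetal 14 (not isolated)
Conditions: iBu2AlH (1.1 equiv), CH2Cl2, −78 °C; then aq. KNaC4H4O6 (potassium sodium tartrate)
Reagents that add atoms: none
Why: Partial reduction of the ester by iBu2AlH at low temperature should stop at the aluminium hemiacetal 14, which collapses to the aldehyde only on work-up, and the stereocentre, being β to the carbonyl, cannot epimerise.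

**Step 7**
Reactants: 15 (3R,4E)-3-[(3E,7E)-3,7-dimethyl-9-(phenylsulfonyl)nona-3,7-dien-1-yl]-4,8-dimethylnona-4,7-dienal; 16 methyl acrylate
Product: 17 methyl (5R,6E)-3-hydroxy-6,10-dimethyl-2-methylidene-5-[(3E,7E)-3,7-dimethyl-9-(phenylsulfonyl)nona-3,7-dien-1-yl]undeca-6,9-dienoate (both C3 epimers)
Conditions: DABCO (1 equiv), excess methyl acrylate, MeOH (minimal), rt
Reagents that add atoms: none
Why: Morita–Baylis–Hillman reaction (conjugate addition of DABCO to the acrylate, aldol addition of the ammonium enolate to the aldehyde, elimination of the amine) should give the α-methylene β-hydroxy ester, whose new carbinol centre (ring carbon C2) forms without control and needs none because it is destroyed in step 9.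

**Step 8**
Reactants: 17 methyl (5R,6E)-3-hydroxy-6,10-dimethyl-2-methylidene-5-[(3E,7E)-3,7-dimethyl-9-(phenylsulfonyl)nona-3,7-dien-1-yl]undeca-6,9-dienoate
Product: 18 methyl (5R,6E)-3-acetoxy-6,10-dimethyl-2-methylidene-5-[(3E,7E)-3,7-dimethyl-9-(phenylsulfonyl)nona-3,7-dien-1-yl]undeca-6,9-dienoate (both C3 epimers)
Conditions: Ac2O, pyridine, DMAP (cat.), CH2Cl2, 0 °C
Reagents that add atoms: acetic anhydride, CC(=O)OC(C)=O
Why: O-Acylation of the secondary allylic alcohol under nucleophilic catalysis at low temperature should give the branched acetate without allylic transposition, turning the C2–O bond into the leaving group for the ring closure.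

**Step 9**
Reactants: 18 methyl (5R,6E)-3-acetoxy-6,10-dimethyl-2-methylidene-5-[(3E,7E)-3,7-dimethyl-9-(phenylsulfonyl)nona-3,7-dien-1-yl]undeca-6,9-dienoate
Product: 21 methyl (1E,4R,7E,11E)-7,11-dimethyl-4-[(2E)-6-methylhepta-2,5-dien-2-yl]-13-(phenylsulfonyl)cyclotetradeca-1,7,11-triene-1-carboxylate (both C13 epimers), via lithiated sulfone 19 (not isolated), via ring ester enolate 20 (not isolated)
Conditions: LiN(SiMe3)2 (1.2 equiv), THF, −20 °C, 18 added by syringe pump (final 2 mM); then AcOH
Reagents that add atoms: none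
Why: LiN(SiMe3)2 removes a proton from the sulfonyl-bearing C13 to give allyl carbanion 19, which adds through its α-carbon to the unsubstituted methylene C14 of the acrylate to give ring enolate 20, and E1cB loss of acetate from C2 then forms the C1=C2 double bond. The closest known reaction types are the SN2′ substitution of Morita–Baylis–Hillman acetates by stabilised carbanions and the intramolecular alkylation of sulfone-stabilised allyl anions used to close 14-membered terpenoid rings. The carbocycle is closed in the 14-endo-trig mode, by conjugate addition to the acrylate terminus. The only new stereocentre, C13, is not controlled and is erased in step 10, while the C1=C2 geometry is controlled by allylic 1,3-strain in enolate 20, which places C3 syn to C14 during the elimination and so should give the E-enoate from either C2 epimer of 18. The step needs α- over γ-attack of the allyl anion (γ-attack would build a 12-membered ring with a quaternary C11), conjugate addition over attack at the acetate carbonyl (soft carbanion, activated acrylate) and ring closure over chain growth (slow addition, high dilution). The E geometry of C11=C12 should be retained because the sulfonyl allyl anion does not rotate about that bond at low temperature.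

**Step 10**
Reactants: 21 methyl (1E,4R,7E,11E)-7,11-dimethyl-4-[(2E)-6-methylhepta-2,5-dien-2-yl]-13-(phenylsulfonyl)cyclotetradeca-1,7,11-triene-1-carboxylate
Product: 22 methyl (1E,4R,7E,11E)-7,11-dimethyl-4-[(2E)-6-methylhepta-2,5-dien-2-yl]cyclotetradeca-1,7,11-triene-1-carboxylate
Conditions: PdCl2[Ph2P(CH2)3PPh2] (cat.), NaBH4, THF/iPrOH, 0 °C to rt
Reagents that add atoms: none
Why: Palladium-catalysed reductive desulfonylation, in which zerovalent palladium formed in the flask ionises the allylic C13–S bond to a π-allyl complex and hydride from NaBH4 attacks its less substituted terminus C13, so that C11=C12 keeps its position and E geometry, both C13 epimers converge on one product and the conjugated ester, inert to NaBH4, survives.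

**Compound list**

1 | (2E,6E)-farnesyl bromide, (2E,6E)-1-bromo-3,7,11-trimethyldodeca-2,6,10-triene | CC(C)=CCC/C(C)=C/CC/C(C)=C/CBr | starting material
2 | sodium benzenesulfinate | [Na+].[O-]S(=O)c1ccccc1 | starting material
3 | (2E,6E)-farnesyl phenyl sulfone, [(2E,6E)-3,7,11-trimethyldodeca-2,6,10-trien-1-yl]sulfonylbenzene | CC(C)=CCC/C(C)=C/CC/C(C)=C/CS(=O)(=O)c1ccccc1 | intermediate
4 | (2E,6E,10E)-2,6,10-trimethyl-12-(phenylsulfonyl)dodeca-2,6,10-trien-1-ol | OC/C(C)=C/CC/C(C)=C/CC/C(C)=C/CS(=O)(=O)c1ccccc1 | intermediate (not isolated)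
5 | (2E,6E,10E)-2,6,10-trimethyl-12-(phenylsulfonyl)dodeca-2,6,10-trienal | O=C/C(C)=C/CC/C(C)=C/CC/C(C)=C/CS(=O)(=O)c1ccccc1 | intermediate
6 | (+)-B-allyldiisopinocampheylborane, allylbis[(1S,2R,3S,5S)-2,6,6-trimethylbicyclo[3.1.1]heptan-3-yl]borane, from (−)-α-pinene | C=CCB([C@H]1C[C@H]2C[C@@H]([C@@H]1C)C2(C)C)[C@H]1C[C@H]2C[C@@H]([C@@H]1C)C2(C)C | starting material
7 | diisopinocampheylborinate ester of alcohol 8 | C=CC[C@@H](OB([C@H]1C[C@H]2C[C@@H]([C@@H]1C)C2(C)C)[C@H]1C[C@H]2C[C@@H]([C@@H]1C)C2(C)C)/C(C)=C/CC/C(C)=C/CC/C(C)=C/CS(=O)(=O)c1ccccc1 | intermediate (not isolated)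
8 | (4R,5E,9E,13E)-5,9,13-trimethyl-15-(phenylsulfonyl)pentadeca-1,5,9,13-tetraen-4-ol | C=CC[C@@H](O)/C(C)=C/CC/C(C)=C/CC/C(C)=C/CS(=O)(=O)c1ccccc1 | intermediate
9 | 2-methyl-2-butene | CC=C(C)C | starting material
10 | (5R,6E,10E,14E)-2,6,10,14-tetramethyl-16-(phenylsulfonyl)hexadeca-2,6,10,14-tetraen-5-ol | CC(C)=CC[C@@H](O)/C(C)=C/CC/C(C)=C/CC/C(C)=C/CS(=O)(=O)c1ccccc1 | intermediate
11 | triethyl orthoacetate | CCOC(C)(OCC)OCC | starting material
12 | 1-ethoxyvinyl ether (mixed ketene acetal) of alcohol 10 | CCOC(=C)O[C@H](CC=C(C)C)/C(C)=C/CC/C(C)=C/CC/C(C)=C/CS(=O)(=O)c1ccccc1 | intermediate (not isolated)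
13 | ethyl (3R,4E)-3-[(3E,7E)-3,7-dimethyl-9-(phenylsulfonyl)nona-3,7-dien-1-yl]-4,8-dimethylnona-4,7-dienoate | CCOC(=O)C[C@H](/C(C)=C/CC=C(C)C)CC/C(C)=C/CC/C(C)=C/CS(=O)(=O)c1ccccc1 | intermediate
14 | diisobutylaluminium hemiacetal of ester 13 | CCOC(O[Al](CC(C)C)CC(C)C)C[C@H](/C(C)=C/CC=C(C)C)CC/C(C)=C/CC/C(C)=C/CS(=O)(=O)c1ccccc1 | intermediate (not isolated)
15 | (3R,4E)-3-[(3E,7E)-3,7-dimethyl-9-(phenylsulfonyl)nona-3,7-dien-1-yl]-4,8-dimethylnona-4,7-dienal | O=CC[C@H](/C(C)=C/CC=C(C)C)CC/C(C)=C/CC/C(C)=C/CS(=O)(=O)c1ccccc1 | intermediate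
16 | methyl acrylate | C=CC(=O)OC | starting material
17 | methyl (5R,6E)-3-hydroxy-6,10-dimethyl-2-methylidene-5-[(3E,7E)-3,7-dimethyl-9-(phenylsulfonyl)nona-3,7-dien-1-yl]undeca-6,9-dienoate, both C3 epimers | C=C(C(=O)OC)C(O)C[C@H](/C(C)=C/CC=C(C)C)CC/C(C)=C/CC/C(C)=C/CS(=O)(=O)c1ccccc1 | intermediate
18 | methyl (5R,6E)-3-acetoxy-6,10-dimethyl-2-methylidene-5-[(3E,7E)-3,7-dimethyl-9-(phenylsulfonyl)nona-3,7-dien-1-yl]undeca-6,9-dienoate, both C3 epimers | C=C(C(=O)OC)C(OC(C)=O)C[C@H](/C(C)=C/CC=C(C)C)CC/C(C)=C/CC/C(C)=C/CS(=O)(=O)c1ccccc1 | intermediate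
19 | lithium salt of 18 deprotonated at the sulfonyl-bearing carbon (C13) | C=C(C(=O)OC)C(OC(C)=O)C[C@H](/C(C)=C/CC=C(C)C)CC/C(C)=C/CC/C(C)=C/[CH-]S(=O)(=O)c1ccccc1.[Li+] | intermediate (not isolated)
20 | lithium ester enolate of the ring-closed adduct (14-membered ring, acetate still on C2, sulfonyl on C13) | COC([O-])=C1C(OC(C)=O)C[C@H](/C(C)=C/CC=C(C)C)CC/C(C)=C/CC/C(C)=C/C(S(=O)(=O)c2ccccc2)C1.[Li+] | intermediate (not isolated)
21 | methyl (1E,4R,7E,11E)-7,11-dimethyl-4-[(2E)-6-methylhepta-2,5-dien-2-yl]-13-(phenylsulfonyl)cyclotetradeca-1,7,11-triene-1-carboxylate, both C13 epimers | COC(=O)/C1=C/C[C@H](/C(C)=C/CC=C(C)C)CC/C(C)=C/CC/C(C)=C/C(S(=O)(=O)c2ccccc2)C1 | intermediate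
22 | methyl (1E,4R,7E,11E)-7,11-dimethyl-4-[(2E)-6-methylhepta-2,5-dien-2-yl]cyclotetradeca-1,7,11-triene-1-carboxylate | COC(=O)/C1=C/C[C@H](/C(C)=C/CC=C(C)C)CC/C(C)=C/CC/C(C)=C/CC1 | target

**Total step count:** 10. **Longest linear sequence:** 10 steps (1 to 22).

**Steps most likely to fail**

1. Step 9. Chain growth by intermolecular conjugate addition may outrun ring closure, the acetyl group may be transferred to the carbanion, and E selectivity of the elimination inside the forming ring may be incomplete. The fallback sets out from 17. NBS/Me2S in CH2Cl2 at 0 °C should convert it, with allylic transposition, into the primary allylic bromide methyl (2Z,5R,6E)-2-(bromomethyl)-6,10-dimethyl-5-[(3E,7E)-3,7-dimethyl-9-(phenylsulfonyl)nona-3,7-dien-1-yl]undeca-2,6,9-trienoate F1, in which the C1=C2 geometry is fixed before cyclisation. The same C13–C14 bond is then closed by direct SN2 displacement of bromide by the lithiated sulfone (LiN(SiMe3)2, THF, high dilution), which comes back to the route at 21.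

2. Step 10. Hydride may be delivered to the tertiary terminus of the π-allyl complex (double-bond migration to C12=C13), the complex may undergo β-hydride elimination to a conjugated triene, or the enoate may suffer conjugate reduction. The fallback sets out from 21. LiOH in THF/MeOH/H2O should give (1E,4R,7E,11E)-7,11-dimethyl-4-[(2E)-6-methylhepta-2,5-dien-2-yl]-13-(phenylsulfonyl)cyclotetradeca-1,7,11-triene-1-carboxylic acid F2. As its lithium carboxylate this is inert to LiBHEt3, so desulfonylation with PdCl2[Ph2P(CH2)3PPh2]/LiBHEt3 in THF at 0 °C can be used to give (1E,4R,7E,11E)-7,11-dimethyl-4-[(2E)-6-methylhepta-2,5-dien-2-yl]cyclotetradeca-1,7,11-triene-1-carboxylic acid F3. Methylation with MeI/K2CO3 in DMF comes back to the route at 22.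

3. Step 7. Addition to the β-branched, lipophilic aldehyde may be very slow, with oligomerisation of the acrylate and aldol self-condensation of the aldehyde taking over. The fallback sets out from 15 and uses vinylalumination in place of amine catalysis. Hydroalumination of methyl propiolate with iBu2AlH/HMPA in THF at 0 °C gives methyl 2-(diisobutylalumanyl)prop-2-enoate F4, which should add to 15 to give the diisobutylaluminium alkoxide of 17 F5. Aqueous work-up comes back to the route at 17.

**Further compounds**

F1 | step 9 | methyl (2Z,5R,6E)-2-(bromomethyl)-6,10-dimethyl-5-[(3E,7E)-3,7-dimethyl-9-(phenylsulfonyl)nona-3,7-dien-1-yl]undeca-2,6,9-trienoate | COC(=O)/C(CBr)=C/C[C@H](/C(C)=C/CC=C(C)C)CC/C(C)=C/CC/C(C)=C/CS(=O)(=O)c1ccccc1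
F2 | step 10 | (1E,4R,7E,11E)-7,11-dimethyl-4-[(2E)-6-methylhepta-2,5-dien-2-yl]-13-(phenylsulfonyl)cyclotetradeca-1,7,11-triene-1-carboxylic acid | OC(=O)/C1=C/C[C@H](/C(C)=C/CC=C(C)C)CC/C(C)=C/CC/C(C)=C/C(S(=O)(=O)c2ccccc2)C1
F3 | step 10 | (1E,4R,7E,11E)-7,11-dimethyl-4-[(2E)-6-methylhepta-2,5-dien-2-yl]cyclotetradeca-1,7,11-triene-1-carboxylic acid | OC(=O)/C1=C/C[C@H](/C(C)=C/CC=C(C)C)CC/C(C)=C/CC/C(C)=C/CC1
F4 | step 7 | methyl 2-(diisobutylalumanyl)prop-2-enoate | C=C(C(=O)OC)[Al](CC(C)C)CC(C)C
F5 | step 7 | diisobutylaluminium alkoxide of 17 | C=C(C(=O)OC)C(O[Al](CC(C)C)CC(C)C)C[C@H](/C(C)=C/CC=C(C)C)CC/C(C)=C/CC/C(C)=C/CS(=O)(=O)c1ccccc1
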